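Cuts: the three O–S bonds are cut first, back to the triol geraldol (3,7,4'-trihydroxy-3'-methoxyflavone). The C3–O bond follows, two hydrogens are formally returned to C5 and C6 of ring A, and the C4–C4a and O1–C2 bonds of ring C are cut last.
Enabling feature: in ring A the oxygen on C7 and the ring oxygen O1 on C8a stand 1,3 to each other, and the acyl-bearing C4a is the neighbour of C8a. C8a–C8–C7(O) therefore maps onto C1–C2–C3(OR) of a 3-alkoxycyclohex-2-enone, and C4a maps onto its alpha' carbon C6.
Fragments: ring B arrives intact in O-benzylvanillin (its CHO carbon becomes C2, the Corey–Fuchs carbon C3, the carbamoyl carbon C4). Ring A arrives as the six-membered carbocycle of cyclohexane-1,3-dione.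
Forward order: the fragments are joined at C4–C4a and ring C is closed at O1–C2 in one operation. Ring A is then dehydrogenated to the benzene level, C3 is hydroxylated, both benzyl ethers are removed and the three hydroxyl groups are sulfated.
Stereochemistry: the target has no stereocentre and no configurable double bond. The sp3 centres of transient intermediates vanish on enolisation and cyclisation.

Key step: step 4

Assumption: the target is taken as the fully protonated tris(hydrogen sulfate) shown by its SMILES; because aryl hydrogen sulfates hydrolyse under their own acidity, the pyridinium salt is the purifiable storage form and the free acid is released only in the last step and kept cold.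

Step 1
Reactants: 1 cyclohexane-1,3-dione; 2 benzyl alcohol
Product: 3 3-(benzyloxy)cyclohex-2-en-1-one
Conditions: p-TsOH·H2O (cat.), toluene, Dean–Stark, reflux
Reagents that add atoms: none
Why: Acid-catalysed condensation of a cyclic 1,3-dione with an alcohol under azeotropic water removal is the standard vinylogous ester synthesis, and the symmetry of 1 allows only one product.

Step 2
Reactants: 4 4-(benzyloxy)-3-methoxybenzaldehyde (O-benzylvanillin, commercial)
Product: 5 1-(benzyloxy)-4-(2,2-dibromoethenyl)-2-methoxybenzene
Conditions: CBr4 (2 equiv), PPh3 (4 equiv), CH2Cl2, 0 °C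
Reagents that add atoms: carbon tetrabromide, BrC(Br)(Br)Br
Why: This is the first stage of the Corey–Fuchs homologation, a Wittig-type dibromoolefination that works well on non-enolisable aromatic aldehydes and leaves aryl ethers untouched.

Step 3
Reactants: 5 1-(benzyloxy)-4-(2,2-dibromoethenyl)-2-methoxybenzene; 6 N-methoxy-N-methylcarbamoyl chloride (commercial)
Product: 8 3-[4-(benzyloxy)-3-methoxyphenyl]-N-methoxy-N-methylprop-2-ynamide, via lithium acetylide 7 (not isolated)
Conditions: n-BuLi (2.1 equiv), THF, −78 → 0 °C; then 6, −78 °C → rt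
Reagents that add atoms: none
Why: The second stage of the Corey–Fuchs reaction (bromine–lithium exchange, elimination and deprotonation) delivers the acetylide, which is trapped in the same flask by addition–elimination at the carbamoyl chloride, a standard entry to alkynyl Weinreb amides in which chloride is by far the better leaving group.

Step 4
Reactants: 3 3-(benzyloxy)cyclohex-2-en-1-one; 8 3-[4-(benzyloxy)-3-methoxyphenyl]-N-methoxy-N-methylprop-2-ynamide
Product: 12 7-(benzyloxy)-2-[4-(benzyloxy)-3-methoxyphenyl]-5,6-dihydro-4H-chromen-4-one, via lithium dienolate 9 (not isolated), via tetrahedral lithium adduct 10 (not isolated), via acetylenic diketone enol 11 (not isolated)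
Conditions: 3 (1.5 equiv), LiN(i-Pr)2 (1.4 equiv), THF, −78 °C; 8, −78 → −20 °C; inverse quench into 1 M HCl, 0 °C; crude 11, CSA (20 mol %), toluene, 50 °C
Reagents that add atoms: none
Why: Lithium diisopropylamide at −78 °C takes the C6 (alpha') proton of 3 irreversibly, as in Stork–Danheiser chemistry, since the gamma protons at C4 are reached only under equilibrating conditions, and this gives the cross-conjugated dienolate 9. The hard lithium enolate attacks the amide carbonyl of 8 rather than the alkyne terminus, which the electron-rich guaiacyl ring deactivates further towards conjugate addition, and the N-methoxy chelate 10 survives until the quench, so the C4–C4a bond forms without a second addition and without an acidic diketone consuming unreacted enolate. The inverse quench into cold aqueous HCl releases 11 and carries the liberated N,O-dimethylhydroxylamine away as its salt before it can add to the ynone, and the brief cold contact spares the benzyl enol ether. Under anhydrous acid catalysis the ring enol oxygen (the former ketone oxygen of 3) adds to the aryl-bearing alkyne carbon in a 6-endo-dig oxa-Michael closure that makes O1–C2 and ring C; the polarisation of the activated ynone and the benzylic stabilisation by ring B place the positive charge on that carbon, which disfavours the 5-exo-dig furanone mode. The closest known reaction types are the Claisen-type acylation of ketone enolates with Weinreb amides and the acid-mediated cyclisation of acetylenic beta-diketones and of 2-hydroxyaryl ynones to gamma-pyranones. No stereocentre is created, and the oxygen pattern of ring A is inherited unchanged from 3, so no regiochemical choice on an aromatic ring is involved.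

Step 5
Reactants: 12 7-(benzyloxy)-2-[4-(benzyloxy)-3-methoxyphenyl]-5,6-dihydro-4H-chromen-4-one
Product: 13 7-(benzyloxy)-2-[4-(benzyloxy)-3-methoxyphenyl]-4H-chromen-4-one
Conditions: DDQ (1.2 equiv), 1,4-dioxane, rt → 60 °C, dark
Reagents that add atoms: none
Why: DDQ dehydrogenation of a 1,3-cyclohexadiene (hydride loss from C5 stabilised through O1, then proton loss from C6) is driven by formation of the benzenoid ring A, and unactivated benzyl ethers resist DDQ in an anhydrous medium without light.

Step 6
Reactants: 13 7-(benzyloxy)-2-[4-(benzyloxy)-3-methoxyphenyl]-4H-chromen-4-one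
Product: 16 7-(benzyloxy)-2-[4-(benzyloxy)-3-methoxyphenyl]-3-hydroxy-4H-chromen-4-one, via 3-lithioflavone 14 (not isolated), via lithium trimethoxyborate 15 (not isolated)
Conditions: LiN(i-Pr)2 (1.5 equiv), THF, −78 °C; B(OMe)3 (3 equiv), −78 → 0 °C; AcOH, 30% H2O2, 0 °C → rt
Reagents that add atoms: hydrogen peroxide, OO
Why: C3 lithiation of flavones with a lithium amide, followed by borylation and peroxide oxidation with 1,2-migration from boron to oxygen, is the established anionic route from flavones to flavonols, and C3–H next to the lithium-coordinating C4 carbonyl is the only proton acidic enough for this base at −78 °C.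

Step 7
Reactants: 16 7-(benzyloxy)-2-[4-(benzyloxy)-3-methoxyphenyl]-3-hydroxy-4H-chromen-4-one
Product: 17 3,7-dihydroxy-2-(4-hydroxy-3-methoxyphenyl)-4H-chromen-4-one (geraldol)
Conditions: H2 (1 atm), 10% Pd/C, THF–MeOH, rt
Reagents that add atoms: none
Why: Catalytic hydrogenolysis cleaves both aryl benzyl ethers, while the tetrasubstituted C2=C3 bond of the flavonol, which is part of the pyranone conjugation, is not reduced at atmospheric pressure.

Step 8
Reactants: 17 3,7-dihydroxy-2-(4-hydroxy-3-methoxyphenyl)-4H-chromen-4-one
Product: 18 tris(pyridinium) salt of geraldol 3,7,4'-tris-O-sulfate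
Conditions: SO3·pyridine (5 equiv per OH), pyridine–DMF, 55 °C; H2O, 0 °C; Sephadex LH-20 (MeOH–H2O)
Reagents that add atoms: sulfur trioxide–pyridine complex, O=S(=O)([O-])[n+]1ccccc1
Why: O-sulfonation of phenolic and enolic hydroxyl groups with an amine–SO3 complex is the standard sulfation method, a large excess and mild heating push all three sites to completion, and the lack of a 5-OH means no strongly chelated hydroxyl has to react.

Step 9
Reactants: 18 tris(pyridinium) salt of geraldol 3,7,4'-tris-O-sulfate
Product: 19 2-[3-methoxy-4-(sulfooxy)phenyl]-4-oxo-4H-chromene-3,7-diyl bis(hydrogen sulfate) (CNP0382475.0)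
Conditions: Dowex 50WX8 (H+ form), H2O, 0–5 °C; freeze-drying
Reagents that add atoms: none
Why: Passage through a strong-acid cation-exchange resin replaces pyridinium by protons without touching the S–O bonds, and low temperature with immediate lyophilisation limits acid-promoted desulfation.

Compound list
1 | cyclohexane-1,3-dione | O=C1CCCC(=O)C1 | starting material
2 | benzyl alcohol | OCc1ccccc1 | starting material
3 | 3-(benzyloxy)cyclohex-2-en-1-one | O=C1C=C(OCc2ccccc2)CCC1 | intermediate
4 | 4-(benzyloxy)-3-methoxybenzaldehyde | COc1cc(C=O)ccc1OCc1ccccc1 | starting material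
5 | 1-(benzyloxy)-4-(2,2-dibromoethenyl)-2-methoxybenzene | COc1cc(C=C(Br)Br)ccc1OCc1ccccc1 | intermediate
6 | N-methoxy-N-methylcarbamoyl chloride | CON(C)C(=O)Cl | starting material
7 | lithium [4-(benzyloxy)-3-methoxyphenyl]acetylide (not isolated) | [Li]C#Cc1ccc(OCc2ccccc2)c(OC)c1 | intermediate
8 | 3-[4-(benzyloxy)-3-methoxyphenyl]-N-methoxy-N-methylprop-2-ynamide | CON(C)C(=O)C#Cc1ccc(OCc2ccccc2)c(OC)c1 | intermediate
9 | lithium 5-(benzyloxy)cyclohexa-1,5-dien-1-olate (not isolated) | [Li]OC1=CCCC(OCc2ccccc2)=C1 | intermediate
10 | lithium 1-[4-(benzyloxy)-2-oxocyclohex-3-en-1-yl]-3-[4-(benzyloxy)-3-methoxyphenyl]-1-[methoxy(methyl)amino]prop-2-yn-1-olate (not isolated, mixture of diastereomers, both centres erased later) | [Li]OC(C#Cc1ccc(OCc2ccccc2)c(OC)c1)(N(C)OC)C1CCC(OCc2ccccc2)=CC1=O | intermediate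
11 | 1-[4-(benzyloxy)-2-hydroxycyclohexa-1,3-dien-1-yl]-3-[4-(benzyloxy)-3-methoxyphenyl]prop-2-yn-1-one (enol tautomer of the acetylenic beta-diketone, not isolated) | OC1=C(C(=O)C#Cc2ccc(OCc3ccccc3)c(OC)c2)CCC(OCc2ccccc2)=C1 | intermediate
12 | 7-(benzyloxy)-2-[4-(benzyloxy)-3-methoxyphenyl]-5,6-dihydro-4H-chromen-4-one | COc1cc(C2=CC(=O)C3=C(C=C(OCc4ccccc4)CC3)O2)ccc1OCc1ccccc1 | intermediate
13 | 7-(benzyloxy)-2-[4-(benzyloxy)-3-methoxyphenyl]-4H-chromen-4-one | COc1cc(-c2cc(=O)c3ccc(OCc4ccccc4)cc3o2)ccc1OCc1ccccc1 | intermediate
14 | 7-(benzyloxy)-2-[4-(benzyloxy)-3-methoxyphenyl]-3-lithio-4H-chromen-4-one (not isolated) | [Li]c1c(-c2ccc(OCc3ccccc3)c(OC)c2)oc2cc(OCc3ccccc3)ccc2c1=O | intermediate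
15 | lithium {7-(benzyloxy)-2-[4-(benzyloxy)-3-methoxyphenyl]-4-oxo-4H-chromen-3-yl}trimethoxyborate (not isolated) | [Li+].CO[B-](OC)(OC)c1c(-c2ccc(OCc3ccccc3)c(OC)c2)oc2cc(OCc3ccccc3)ccc2c1=O | intermediate
16 | 7-(benzyloxy)-2-[4-(benzyloxy)-3-methoxyphenyl]-3-hydroxy-4H-chromen-4-one | COc1cc(-c2oc3cc(OCc4ccccc4)ccc3c(=O)c2O)ccc1OCc1ccccc1 | intermediate
17 | 3,7-dihydroxy-2-(4-hydroxy-3-methoxyphenyl)-4H-chromen-4-one (geraldol) | COc1cc(-c2oc3cc(O)ccc3c(=O)c2O)ccc1O | intermediate
18 | tris(pyridinium) 2-[3-methoxy-4-(sulfonatooxy)phenyl]-4-oxo-4H-chromene-3,7-diyl bis(sulfate) | COc1cc(-c2oc3cc(OS(=O)(=O)[O-])ccc3c(=O)c2OS(=O)(=O)[O-])ccc1OS(=O)(=O)[O-].c1cc[nH+]cc1.c1cc[nH+]cc1.c1cc[nH+]cc1 | intermediate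
19 | 2-[3-methoxy-4-(sulfooxy)phenyl]-4-oxo-4H-chromene-3,7-diyl bis(hydrogen sulfate) (CNP0382475.0) | COc1cc(-c2oc3cc(OS(=O)(=O)O)ccc3c(=O)c2OS(=O)(=O)O)ccc1OS(=O)(=O)O | target

Total step count: 9.
Longest linear sequence: 8 steps (4 → 5 → 8 → 12 → 13 → 16 → 17 → 18 → 19). Step 1 is a one-step side branch.

Steps most likely to fail

Step 4. The acylation may stall at the temperature at which the kinetic dienolate keeps its regiochemistry. The enolate may also add in conjugate fashion to the alkyne, or equilibrate to the extended gamma-dienolate on warming. The fallback replaces acylation by aldol addition and oxidation and forms the same C4–C4a bond. It sets out from dibromoalkene 5. Acetylide 7 is generated as in step 3 and formylated with DMF to give 3-[4-(benzyloxy)-3-methoxyphenyl]prop-2-ynal F1. This much more electrophilic carbonyl partner is added at −78 °C to dienolate 9 (from 3 and lithium diisopropylamide) to give the propargylic aldol 3-(benzyloxy)-6-{3-[4-(benzyloxy)-3-methoxyphenyl]-1-hydroxyprop-2-yn-1-yl}cyclohex-2-en-1-one F2 as a mixture of diastereomers. Dess–Martin periodinane in CH2Cl2 oxidises the carbinol. The route is rejoined at diketone enol 11, which is cyclised to 12 with CSA as in step 4.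

Step 6. Metalation may be incomplete, the lithiated pyranone may add to unreacted flavone, or the metalated ring C may open before the borate is formed. The fallback replaces the anionic sequence by electrophilic oxygen transfer. It sets out from flavone 13. Dimethyldioxirane in acetone–CH2Cl2 at 0 °C epoxidises the enol-ether-like C2=C3 bond to give the cis-fused racemic 7-(benzyloxy)-2-[4-(benzyloxy)-3-methoxyphenyl]-2,3-epoxy-2,3-dihydro-4H-chromen-4-one F3. With catalytic p-TsOH the epoxide opens at the O1- and aryl-stabilised C2 and loses the C3 proton, which brings the route back at flavonol 16.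

Step 8. Sulfation may stop short of completion, most likely at the C3 hydroxyl that is hydrogen-bonded to the C4 carbonyl. Partly sulfated anions are hard to separate, and desulfation during work-up would add to the problem. The fallback installs protected, neutral sulfate diesters. It sets out from triol 17. 2,2,2-Trichloroethyl chlorosulfate, Et3N and DMAP in THF give geraldol 3,7,4'-tris(2,2,2-trichloroethyl sulfate) F4, which is purified on silica gel so that under-sulfated material is removed at a neutral stage. Zn dust and HCO2NH4 in MeOH unmask all three groups by reductive fragmentation to give the triammonium salt of geraldol 3,7,4'-tris-O-sulfate F5. This salt passes through the H+ resin of step 9, and the route comes back at 19.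

Further compounds
F1 | step 4 | 3-[4-(benzyloxy)-3-methoxyphenyl]prop-2-ynal | O=CC#Cc1ccc(OCc2ccccc2)c(OC)c1
F2 | step 4 | 3-(benzyloxy)-6-{3-[4-(benzyloxy)-3-methoxyphenyl]-1-hydroxyprop-2-yn-1-yl}cyclohex-2-en-1-one (mixture of diastereomers, both centres erased on oxidation and enolisation) | OC(C#Cc1ccc(OCc2ccccc2)c(OC)c1)C1CCC(OCc2ccccc2)=CC1=O
F3 | step 6 | 7-(benzyloxy)-2-[4-(benzyloxy)-3-methoxyphenyl]-2,3-epoxy-2,3-dihydro-4H-chromen-4-one (cis-fused, racemic, one enantiomer drawn) | O=C1[C@@H]2O[C@]2(c2ccc(OCc3ccccc3)c(OC)c2)Oc2cc(OCc3ccccc3)ccc12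
F4 | step 8 | geraldol 3,7,4'-tris(2,2,2-trichloroethyl sulfate) | COc1cc(-c2oc3cc(OS(=O)(=O)OCC(Cl)(Cl)Cl)ccc3c(=O)c2OS(=O)(=O)OCC(Cl)(Cl)Cl)ccc1OS(=O)(=O)OCC(Cl)(Cl)Cl
F5 | step 8 | triammonium salt of geraldol 3,7,4'-tris-O-sulfate | COc1cc(-c2oc3cc(OS(=O)(=O)[O-])ccc3c(=O)c2OS(=O)(=O)[O-])ccc1OS(=O)(=O)[O-].[NH4+].[NH4+].[NH4+]
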